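**Retrosynthetic overview**

1. The target comes from its trimethyl ester by SN2 demethylation. The ester comes from a keto-diene in which one reductive radical cascade closes ring D (C16–C13) and ring C (C12–C11) together.
2. The cascade substrate is a trans-fused ring A/B bicycle with an exocyclic C9 methylene and a quaternary C8 (allyl on the α face, acetonyl on the β face, carried until late as its 2-methoxyallyl enol ether). It is made by sequential C8 alkylation and methylenation of a C9 ketone.
3. Ring A comes from a Nazarov-reagent double Michael annulation onto a ring B cyclopentenone diester, which sets C10. A dehydrogenation/hydrogenation pair then turns the cis fusion into trans. C4 is set by β-keto ester methylation and C3 by hydride reduction.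
4. Ring B is the starting cyclopentanone, which already carries C7. Ring order: B, then A, then C and D in one operation.

**Conventions and assumptions**

- Atom labels C1–C20 are those of the gibberellane skeleton of the target. Ring A = C1–C5, C10; ring B = C5, C6, C8, C9, C10; ring C = C8, C9, C11–C14; ring D = C8, C13–C16. α is the face of the C20 carboxyl; β is the face of H5 and H9.
- Assumption: methyl 5-methoxy-3-oxopentanoate (a stable precursor of the Nazarov reagent) and racemic methyl 3-oxocyclopentane-1-carboxylate are purchased.
- Assumption: 3-bromo-2-methoxyprop-1-ene (2-methoxyallyl bromide) is purchased and used fresh; it can also be made in one operation from 2-methoxypropene and N-bromosuccinimide.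
- Assumption: in step 3 the cinchonidinium catalyst or its cinchoninium pseudo-enantiomer is used, whichever gives the C10 configuration drawn.

**Route**

Step 1
Reactants: 1 methyl 3-oxocyclopentane-1-carboxylate
Product: 2 dimethyl 4-oxocyclopentane-1,3-dicarboxylate
Conditions: NaH (2.2 equiv), (MeO)2CO, THF, 65 °C; AcOH
Reagents that add atoms: dimethyl carbonate, COC(=O)OC
Why: Claisen-type carbomethoxylation of the ketone enolate under thermodynamic control puts the new ester (C20) on the less hindered α-carbon (future C10), the product being held as its stabilised β-keto ester enolate; no target stereocentre is fixed here.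

Step 2
Reactants: 2 dimethyl 4-oxocyclopentane-1,3-dicarboxylate
Product: 4 dimethyl 4-oxocyclopent-2-ene-1,3-dicarboxylate, via α-phenylselanyl keto diester 3 (not isolated)
Conditions: PhSeCl, pyridine, CH2Cl2, 0 °C; 30% H2O2, 0 °C; used crude
Reagents that add atoms: none
Why: Reich selenoxide syn-elimination: the β-keto ester is selenenylated at C10 and the selenoxide eliminates toward the only β-hydrogens (C5), giving the alkylidene β-keto ester.

Step 3
Reactants: 4 dimethyl 4-oxocyclopent-2-ene-1,3-dicarboxylate; 5 methyl 5-methoxy-3-oxopentanoate
Product: 8 cis-fused ring A/B enol triester, via Nazarov reagent 6 (not isolated), via C10 Michael adduct 7 (not isolated)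
Conditions: N-(9-anthracenylmethyl)cinchonidinium bromide (10 mol %), Cs2CO3 (30 mol %), toluene, −30 → 0 °C
Reagents that add atoms: none
Why: Proposed new method: base releases 6 from 5 by E1cB loss of methanol and turns 4 into its achiral cross-conjugated dienolate, which as a chiral ammonium ion pair adds through C10 to the vinyl ketone (asymmetric phase-transfer Michael addition, the step that sets the C10 quaternary centre), after which the side-chain β-keto ester closes ring A by 6-exo Michael addition to C5 on the face of C1 (cis fusion); the closest known reactions are the Cs2CO3 double Michael annulation of Nazarov reagents (Deslongchamps) and cinchona phase-transfer Michael additions of cyclic β-keto esters to vinyl ketones.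

Step 4
Reactants: 8 cis-fused ring A/B enol triester
Product: 11 conjugated dienol triester, via C4 selenide 9 (not isolated), via alkylidene keto ester 10 (not isolated)
Conditions: PhSeCl, pyridine, CH2Cl2, 0 °C; 30% H2O2, 0 °C; Et3N (10 mol %), rt
Reagents that add atoms: none
Why: A second Reich selenoxide elimination (selenium enters on the convex face, syn to H5) removes H5, and amine-mediated tautomerisation moves the double bond to C5=C6 in conjugation with the C7 ester, so the wrongly set C5 and the undefined C6 are erased and only C10 stays stereogenic.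

Step 5
Reactants: 11 conjugated dienol triester
Product: 12 trans-fused ring A/B enol triester
Conditions: H2 (3 atm), 10% Pd/C, EtOAc, rt
Reagents that add atoms: none
Why: Heterogeneous catalytic hydrogenation adds both hydrogens syn to the tetrasubstituted C5=C6 enoate from the β face, opposite the angular C20 ester, which gives the trans ring fusion (H5 β) and H6 β (C7 ester α), while the chelated β-keto ester enol is not reduced.

Step 6
Reactants: 12 trans-fused ring A/B enol triester
Product: 14 8α-allyl-8β-(2-methoxyallyl) ketone, via C8-allyl ketone 13 (not isolated)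
Conditions: LiN(i-Pr)2 (2.1 equiv), THF, −78 °C; allyl bromide (1.0 equiv); LiN(i-Pr)2 (1.1 equiv); 3-bromo-2-methoxyprop-1-ene (1.2 equiv), −78 → −20 °C; AcOH (1.2 equiv), −40 °C; sat. aq NaHCO3
Reagents that add atoms: allyl bromide, C=CCBr; 3-bromo-2-methoxyprop-1-ene, C=C(OC)CBr
Why: Two successive enolate alkylations of the dianion (the β-keto ester sits as its unreactive lithium enolate, the kinetic C9 ketone enolate reacts at C8, the only enolisable position) build the quaternary C8, and the second electrophile enters trans to the adjacent α-oriented C7 ester, so allyl ends α (C14) and the 2-methoxyallyl group β (C15), the latter being a masked acetonyl group (C15–C16–C17) that is inert to base, ylide and hydride.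

Step 7
Reactants: 14 8α-allyl-8β-(2-methoxyallyl) ketone
Product: 15 C9-methylene triester
Conditions: Ph3PCH3Br (5 equiv), KN(SiMe3)2 (6 equiv), toluene, 0 → 100 °C; AcOH (to pH 7), 0 °C
Reagents that add atoms: methyltriphenylphosphonium bromide, C[P+](c1ccccc1)(c1ccccc1)c1ccccc1.[Br-]
Why: Wittig methylenation under forcing potassium-ylide conditions (as used for fenchone-type ketones) converts the C9 ketone, which is the only free carbonyl because the β-keto ester is present as its potassium enolate, into the exocyclic C9=C11 alkene, the enol ether being untouched and any C6 epimerisation being of no consequence because C6 is equilibrated in the next step.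

Step 8
Reactants: 15 C9-methylene triester
Product: 17 4β-methyl 3-ketone, via 6β-ester enol 16 (not isolated)
Conditions: NaOMe (2 equiv), MeOH, 55 °C; AcOH (1 equiv); MeI, rt
Reagents that add atoms: iodomethane, CI
Why: Methoxide equilibrates the C6 ester (the only epimerisable centre, the β-keto ester being masked as its enolate) to the more stable β orientation trans to the C4–C5 bond and to the C20 ester, and the sodium enolate is then C-methylated from the β face, anti to the axial C20 ester (classical β-keto ester alkylation), which puts C18 β and the C19 ester α.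

Step 9
Reactants: 17 4β-methyl 3-ketone
Product: 19 8β-acetonyl keto-diene, via 3β-alcohol enol ether 18 (not isolated)
Conditions: LiBH(s-Bu)3 (1.3 equiv), THF, −78 °C; 1 M HCl, THF, −78 → 0 °C
Reagents that add atoms: water, O
Why: Bulky trialkylborohydride reduction of the only ketone occurs by equatorial attack on the ring A cyclohexanone and gives the axial 3β-alcohol, and the dilute-acid work-up then destroys the excess hydride and hydrolyses the 2-methoxyallyl enol ether to the methyl ketone (C16=O, C17 methyl) under conditions that leave both alkenes untouched (enol ether hydrolysis).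

Step 10
Reactants: 19 8β-acetonyl keto-diene
Product: 21 tetracyclic trimethyl ester, via spirocyclic C12 radical 20 (not isolated)
Conditions: SmI2 (2.5 equiv, added over 3 h), HMPA (10 equiv), t-BuOH (3 equiv), THF, −20 → 0 °C
Reagents that add atoms: none
Why: Proposed new method: SmI2/HMPA generates the C16 ketyl, which adds 5-exo to the allyl group with the O–Sm group anti to the alkene (Molander ketyl–olefin cyclisation; puts 16-OH on the side of C14 and the methyl endo), the C12 radical whose CH2 points to C9 then closes ring C by 6-endo attack on the unsubstituted terminus of the C9=C11 alkene (5-exo attack would hit a carbon flanked by two quaternary centres), which fixes the C13 bridgehead, and the tertiary C9 radical is reduced and protonated from the β face opposite the C20 ester (H9 β); the closest known reactions are SmI2 ketyl–olefin cyclisations and SmI2 radical cyclisation cascades.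

Step 11
Reactants: 21 tetracyclic trimethyl ester
Product: 22 target tricarboxylic acid (CNP0183110.3)
Conditions: LiSPr (10 equiv), HMPA, 50 °C; 1 M HCl, 0 °C
Reagents that add atoms: none
Why: SN2 O-demethylation of the three hindered methyl esters by thiolate (Bartlett–Johnson conditions, standard for gibberellin methyl esters) frees the three acids without touching any stereocentre.

**Compound list**

1 | methyl 3-oxocyclopentane-1-carboxylate (racemic) | COC(=O)C1CCC(=O)C1 | starting material
2 | dimethyl 4-oxocyclopentane-1,3-dicarboxylate (stereoisomer mixture) | COC(=O)C1CC(=O)C(C(=O)OC)C1 | intermediate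
3 | dimethyl 4-oxo-3-(phenylselanyl)cyclopentane-1,3-dicarboxylate | COC(=O)C1CC(=O)C(C(=O)OC)([Se]c2ccccc2)C1 | intermediate
4 | dimethyl 4-oxocyclopent-2-ene-1,3-dicarboxylate (racemic; ring B with C9 ketone, C10=C5 alkene, esters on C6 and C10) | COC(=O)C1CC(=O)C(C(=O)OC)=C1 | intermediate
5 | methyl 5-methoxy-3-oxopentanoate | COCCC(=O)CC(=O)OC | starting material
6 | methyl 3-oxopent-4-enoate (Nazarov reagent) | C=CC(=O)CC(=O)OC | intermediate
7 | dimethyl 3-(5-methoxy-3,5-dioxopentyl)-4-oxocyclopent-1-ene-1,3-dicarboxylate, C10 configured as in the target (C20 ester α) | COC(=O)CC(=O)CC[C@]1(C(=O)OC)C=C(C(=O)OC)CC1=O | intermediate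
8 | cis-fused ring A/B bicycle (bicyclo[4.3.0]nonane core): 3-enol, methyl esters on C4, C6 and C10, C9 ketone; H5 α and C20 ester α; C6 epimer mixture | COC(=O)C1=C(O)CC[C@@]2(C(=O)OC)C(=O)CC(C(=O)OC)[C@@H]12 | intermediate
9 | 4-phenylselanyl 3,9-diketone of 8 (keto form), selenium α, syn to H5 | COC(=O)[C@@]1([Se]c3ccccc3)C(=O)CC[C@@]2(C(=O)OC)C(=O)CC(C(=O)OC)[C@@H]12 | intermediate
10 | alkylidene β-keto ester: C4=C5 alkene, C3 and C9 ketones, esters on C4, C6, C10 | COC(=O)C1=C2C(C(=O)OC)CC(=O)[C@]2(C(=O)OC)CCC1=O | intermediate
11 | conjugated dienol triester: 3-enol (C3=C4), C5=C6 alkene, C9 ketone, esters on C4, C6, C10; C10 the only stereocentre | COC(=O)C1=C(O)CC[C@@]2(C(=O)OC)C(=O)CC(C(=O)OC)=C12 | intermediate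
12 | trans-fused ring A/B enol triester: H5 β, C20 ester α, C7 ester α, C9 ketone | COC(=O)C1=C(O)CC[C@@]2(C(=O)OC)C(=O)C[C@H](C(=O)OC)[C@H]12 | intermediate
13 | 8-allyl derivative of 12 (C8 epimer mixture) | COC(=O)C1=C(O)CC[C@@]2(C(=O)OC)C(=O)C(CC=C)[C@H](C(=O)OC)[C@H]12 | intermediate
14 | 8α-allyl-8β-(2-methoxyallyl) derivative of 12 (C9 ketone, C7 ester α) | COC(=O)C1=C(O)CC[C@@]2(C(=O)OC)C(=O)[C@@](CC=C)(CC(=C)OC)[C@H](C(=O)OC)[C@H]12 | intermediate
15 | C9-methylene analogue of 14 (C9=C11H2, C7 ester α) | COC(=O)C1=C(O)CC[C@@]2(C(=O)OC)C(=C)[C@@](CC=C)(CC(=C)OC)[C@H](C(=O)OC)[C@H]12 | intermediate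
16 | C6 epimer of 15 (C7 ester β) | COC(=O)C1=C(O)CC[C@@]2(C(=O)OC)C(=C)[C@@](CC=C)(CC(=C)OC)[C@@H](C(=O)OC)[C@H]12 | intermediate
17 | 3-ketone with quaternary C4 (C18 methyl β, C19 ester α), C7 ester β, 8α-allyl, 8β-(2-methoxyallyl), C9 methylene, C20 ester α | C[C@]1(C(=O)OC)[C@H]2[C@H](C(=O)OC)[C@@](CC(=C)OC)(CC=C)C(=C)[C@]2(C(=O)OC)CCC1=O | intermediate
18 | 3β-alcohol of 17, enol ether intact | C[C@]1(C(=O)OC)[C@H]2[C@H](C(=O)OC)[C@@](CC(=C)OC)(CC=C)C(=C)[C@]2(C(=O)OC)CC[C@@H]1O | intermediate
19 | 8β-(2-oxopropyl) keto-diene: 3β-OH, methyl ketone C16 with C17 methyl, 8α-allyl, C9 methylene | C[C@]1(C(=O)OC)[C@H]2[C@H](C(=O)OC)[C@@](CC(C)=O)(CC=C)C(=C)[C@]2(C(=O)OC)CC[C@@H]1O | intermediate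
20 | ring D closed (C16–C13 bond), C12 primary radical, drawn as the free alcohol; oxygen bound to trivalent samarium in the flask | C[C@]1(C(=O)OC)[C@H]2[C@H](C(=O)OC)[C@@]3(C[C@@H]([CH2])[C@](C)(O)C3)C(=C)[C@]2(C(=O)OC)CC[C@@H]1O | intermediate
21 | trimethyl ester of the target (7,19,20-trimethyl ester; 3β-OH; 16-OH on the side of C14, C17 methyl endo) | C[C@]1(C(=O)OC)[C@H]2[C@H](C(=O)OC)[C@@]34C[C@@H](CC[C@H]3[C@]2(C(=O)OC)CC[C@@H]1O)[C@](C)(O)C4 | intermediate
22 | 3β,16-dihydroxygibberellane-7,19,20-trioic acid in the α/β convention above, 16-OH on the side of C14 (CNP0183110.3) | C[C@]1(C(=O)O)[C@H]2[C@H](C(=O)O)[C@@]34C[C@@H](CC[C@H]3[C@]2(C(=O)O)CC[C@@H]1O)[C@](C)(O)C4 | target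

**Step count and risks**

Total step count: 11. Longest linear sequence: 11 steps (1 to 22).

The three steps most likely to fail:

Step 10 (radical cascade). The C12 radical may be reduced by SmI2 before it closes ring C. The first cyclisation may give the C13 epimer that cannot close. The C9 radical may be quenched from the α face. The fallback sets out from keto-diene 19 and changes both the initiating radical and the way C16 is oxygenated. Condensation with hydrazine hydrate (Et3N, EtOH, rt) gives the C16 hydrazone F1. Iodine and tetramethylguanidine in THF (Barton vinyl iodide synthesis) convert it to the 8β-(2-iodoallyl) diene F2. Bu3SnH (slow addition) and AIBN in benzene at 80 °C then generate the C16 vinyl radical, which closes ring D and then ring C with no one-electron reductant present, giving the 16-methylene triester F3. Mukaiyama hydration (Co(acac)2, PhSiH3, O2, i-PrOH) delivers the hydroxyl from the exo face of the C16 radical and comes back to the route at 21.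

Step 3 (asymmetric double Michael annulation). The enantioselectivity is unproven and the Nazarov reagent can polymerise. The fallback sets out from 4 (with 5) and replaces catalysis by resolution. The annulation is run with Cs2CO3 alone to give racemic 8, and steps 4 and 5 are run unchanged to racemic 12. Condensation with (S)-1-phenylethylamine (toluene, cat. AcOH, 4 Å sieves) gives two diastereomeric enamino esters; the desired one, the (S)-1-phenylethylamine enamino ester F4, is separated by crystallisation or chromatography. Hydrolysis with aqueous AcOH/THF comes back to the route at enantiopure 12.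

Step 7 (methylenation of a ketone flanked by two quaternary carbons). The Wittig reaction may stall. The fallback sets out from 14 and uses addition then elimination instead of olefination. MeLi/CeCl3 in THF at −78 °C adds to the C9 ketone to give the C9 tertiary methyl carbinol F5. Dehydration with the Burgess reagent in benzene at 50 °C, which is neutral and spares the enol ether, can only run toward the new methyl group, because C8 and C10 carry no hydrogen, and comes back to the route at 15.

**Further compounds**

F1 | step 10 | C16 hydrazone of 19 | C[C@]1(C(=O)OC)[C@H]2[C@H](C(=O)OC)[C@@](CC(C)=NN)(CC=C)C(=C)[C@]2(C(=O)OC)CC[C@@H]1O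
F2 | step 10 | 8β-(2-iodoallyl) analogue of 19 (C16 vinyl iodide) | C[C@]1(C(=O)OC)[C@H]2[C@H](C(=O)OC)[C@@](CC(I)=C)(CC=C)C(=C)[C@]2(C(=O)OC)CC[C@@H]1O
F3 | step 10 | 16-methylene triester (16-ene analogue of 21, no 16-OH) | C[C@]1(C(=O)OC)[C@H]2[C@H](C(=O)OC)[C@@]34C[C@@H](CC[C@H]3[C@]2(C(=O)OC)CC[C@@H]1O)C(=C)C4
F4 | step 3 | (S)-1-phenylethylamine enamino ester of 12 (amine on C3) | COC(=O)C1=C(N[C@@H](C)c3ccccc3)CC[C@@]2(C(=O)OC)C(=O)C[C@H](C(=O)OC)[C@H]12
F5 | step 7 | C9 tertiary methyl carbinol of 14 (C9 epimer mixture) | COC(=O)C1=C(O)CC[C@@]2(C(=O)OC)C(C)(O)[C@@](CC=C)(CC(=C)OC)[C@H](C(=O)OC)[C@H]12
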